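Ring A is not benzylated but built. Its alternating oxygen/carbon pattern is cut into two three-carbon pieces. C8–C8a–C4a is the side-chain carbon plus C2–C3 of a 4-pyrone that already contains O1 and carries the two-ring chain. C5–C6–C7 is a malonyl unit whose central carbon bears the three-ring chain, stored as a dihydrocoumarin-3-carbonyl chloride. One [3+3] annulation forms C7–C8 and C4a–C5, closes the hexasubstituted ring as a chromone, releases the chain phenol from its lactone and fixes the C6/C8 assignment by connectivity alone. The precursors are a pyrone silyl dienol ether and that acid chloride. C2 is set afterwards by asymmetric conjugate phenylation.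

Key step: step 14

Assumption: flavanone numbering (O1, C2–C8a) is used for these atoms also in the precursors; 2-methyl-4H-pyran-4-one is taken as a catalogue compound; centres that are erased later (carbinols, THP acetal carbon, C3 of the dihydrocoumarins, C8 of 19) are carried as mixtures and drawn without configuration, and the geometry of the exocyclic double bond of 18 is immaterial.

Step 1
Reactants: 1 2-(benzyloxy)benzaldehyde; 2 4-(tetrahydro-2H-pyran-2-yloxy)phenylmagnesium bromide
Product: 3 [2-(benzyloxy)phenyl][4-(tetrahydro-2H-pyran-2-yloxy)phenyl]methanol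
Conditions: THF, 0 °C → rt; aqueous work-up
Reagents that add atoms: none
Why: Grignard 1,2-addition to an aromatic aldehyde should be clean; the carbinol centre forms without control and is erased in step 2.

Step 2
Reactants: 3 [2-(benzyloxy)phenyl][4-(tetrahydro-2H-pyran-2-yloxy)phenyl]methanol
Product: 4 4-[2-(benzyloxy)benzyl]phenol
Conditions: Et3SiH (3.5 equiv), TFA, CH2Cl2, 0 °C
Reagents that add atoms: none
Why: Ionic hydrogenation: the diarylmethyl cation, stabilised by an ortho and a para oxygen donor, is captured by silane hydride, the THP acetal is cleaved reductively in the same medium, and the aryl benzyl ether tolerates cold TFA.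

Step 3
Reactants: 4 4-[2-(benzyloxy)benzyl]phenol
Product: 5 5-[2-(benzyloxy)benzyl]-2-hydroxybenzaldehyde
Conditions: MgCl2, Et3N, (CH2O)n, MeCN, reflux; 1 M HCl
Reagents that add atoms: paraformaldehyde (as formaldehyde) C=O
Why: Casnati–Skattebøl ortho-formylation: the magnesium phenoxide delivers formaldehyde only ortho to the single free phenol (both ortho sites equivalent, para blocked) and a second formaldehyde oxidises the benzylic alkoxide, so the benzyl-protected ring stays untouched.

Step 4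
Reactants: 5 5-[2-(benzyloxy)benzyl]-2-hydroxybenzaldehyde
Product: 6 2-(benzyloxy)-5-[2-(benzyloxy)benzyl]benzaldehyde
Conditions: BnBr, K2CO3, DMF, rt
Reagents that add atoms: benzyl bromide BrCc1ccccc1
Why: Williamson etherification of the acidic salicylaldehyde phenol.

Step 5
Reactants: 6 2-(benzyloxy)-5-[2-(benzyloxy)benzyl]benzaldehyde; 2 4-(tetrahydro-2H-pyran-2-yloxy)phenylmagnesium bromide
Product: 7 {2-(benzyloxy)-5-[2-(benzyloxy)benzyl]phenyl}[4-(tetrahydro-2H-pyran-2-yloxy)phenyl]methanol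
Conditions: THF, 0 °C → rt; aqueous work-up
Reagents that add atoms: none
Why: Grignard 1,2-addition as in step 1; the uncontrolled carbinol centre is erased in step 6.

Step 6
Reactants: 7 {2-(benzyloxy)-5-[2-(benzyloxy)benzyl]phenyl}[4-(tetrahydro-2H-pyran-2-yloxy)phenyl]methanol
Product: 8 4-{2-(benzyloxy)-5-[2-(benzyloxy)benzyl]benzyl}phenol
Conditions: Et3SiH (3.5 equiv), TFA, CH2Cl2, 0 °C
Reagents that add atoms: none
Why: Ionic hydrogenation with simultaneous reductive THP cleavage, as in step 2.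

Step 7
Reactants: 8 4-{2-(benzyloxy)-5-[2-(benzyloxy)benzyl]benzyl}phenol
Product: 9 5-{2-(benzyloxy)-5-[2-(benzyloxy)benzyl]benzyl}-2-hydroxybenzaldehyde
Conditions: MgCl2, Et3N, (CH2O)n, MeCN, reflux; 1 M HCl
Reagents that add atoms: paraformaldehyde (as formaldehyde) C=O
Why: Casnati–Skattebøl ortho-formylation, directed by the only free phenol as in step 3.

Step 8
Reactants: 9 5-{2-(benzyloxy)-5-[2-(benzyloxy)benzyl]benzyl}-2-hydroxybenzaldehyde; 10 Meldrum's acid
Product: 11 6-{2-(benzyloxy)-5-[2-(benzyloxy)benzyl]benzyl}-2-oxo-2H-chromene-3-carboxylic acid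
Conditions: piperidinium acetate (cat.), EtOH, reflux
Reagents that add atoms: none
Why: Knoevenagel condensation followed by attack of the ortho phenol on a Meldrum's acid carbonyl (loss of acetone) is the standard entry to coumarin-3-carboxylic acids and stores the first chain phenol as a lactone.

Step 9
Reactants: 11 6-{2-(benzyloxy)-5-[2-(benzyloxy)benzyl]benzyl}-2-oxo-2H-chromene-3-carboxylic acid
Product: 12 6-{2-(benzyloxy)-5-[2-(benzyloxy)benzyl]benzyl}-2-oxochromane-3-carboxylic acid (racemic)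
Conditions: NaBH4, THF–MeOH, 0 °C; 1 M HCl
Reagents that add atoms: none
Why: Conjugate hydride addition to the doubly activated C3=C4 bond of a 3-carboxycoumarin; the malonate-type enolate formed shields the lactone from further reduction, and the new C3 centre is racemic, labile and erased in step 14.

Step 10
Reactants: 12 6-{2-(benzyloxy)-5-[2-(benzyloxy)benzyl]benzyl}-2-oxochromane-3-carboxylic acid
Product: 13 6-{2-(benzyloxy)-5-[2-(benzyloxy)benzyl]benzyl}-2-oxochromane-3-carbonyl chloride
Conditions: (COCl)2, DMF (cat.), CH2Cl2, 0 °C → rt; used crude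
Reagents that add atoms: oxalyl chloride O=C(Cl)C(=O)Cl
Why: Vilsmeier-type acid chloride formation under cold, neutral conditions, as used for malonic half esters; lactone and benzyl ethers are inert.

Step 11
Reactants: 14 2-methyl-4H-pyran-4-one; 6 2-(benzyloxy)-5-[2-(benzyloxy)benzyl]benzaldehyde
Product: 16 (E)-2-(2-{2-(benzyloxy)-5-[2-(benzyloxy)benzyl]phenyl}ethenyl)-4H-pyran-4-one, via lateral aldol adduct 15 (not isolated)
Conditions: NaOEt, EtOH–THF, 0 °C → rt
Reagents that add atoms: none
Why: Vinylogous Claisen–Schmidt condensation: the 2-methyl group is the only acidic site of the pyrone, and E1cB loss of water from 15 gives the conjugated E-styrylpyrone.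

Step 12
Reactants: 16 (E)-2-(2-{2-(benzyloxy)-5-[2-(benzyloxy)benzyl]phenyl}ethenyl)-4H-pyran-4-one
Product: 17 2-(2-{2-(benzyloxy)-5-[2-(benzyloxy)benzyl]phenyl}ethyl)-4H-pyran-4-one
Conditions: H2 (5 atm), RhCl(PPh3)3 (5 mol %), toluene–EtOH, 50 °C
Reagents that add atoms: none
Why: Homogeneous hydrogenation with Wilkinson's catalyst should reduce the unhindered disubstituted styryl bond but neither the push–pull pyrone double bonds nor the aryl benzyl ethers.

Step 13
Reactants: 17 2-(2-{2-(benzyloxy)-5-[2-(benzyloxy)benzyl]phenyl}ethyl)-4H-pyran-4-one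
Product: 18 2-(2-{2-(benzyloxy)-5-[2-(benzyloxy)benzyl]phenyl}ethylidene)-4-(trimethylsilyloxy)-2H-pyran
Conditions: LiHMDS, THF, −78 °C; TMSCl, −78 → 0 °C; evaporation, pentane, filtration under argon; used at once
Reagents that add atoms: chlorotrimethylsilane C[Si](C)(C)Cl
Why: Lateral (γ) deprotonation of a 2-alkyl-4-pyrone, which has no other acidic C–H, then O-silylation of the extended enolate, as in silyl dienol ether formation from vinylogous esters such as dioxinones.

Step 14
Reactants: 18 2-(2-{2-(benzyloxy)-5-[2-(benzyloxy)benzyl]phenyl}ethylidene)-4-(trimethylsilyloxy)-2H-pyran; 13 6-{2-(benzyloxy)-5-[2-(benzyloxy)benzyl]benzyl}-2-oxochromane-3-carbonyl chloride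
Product: 21 8-{2-(benzyloxy)-5-[2-(benzyloxy)benzyl]benzyl}-6-(5-{2-(benzyloxy)-5-[2-(benzyloxy)benzyl]benzyl}-2-hydroxybenzyl)-5,7-dihydroxy-4H-chromen-4-one, via C8-acylated pyrone 19 (not isolated), via acylketene 20 (not isolated)
Conditions: CH2Cl2, −78 °C → rt; then Et3N (2 equiv), rt → 40 °C; 1 M HCl
Reagents that add atoms: none
Why: Proposed new method: the exocyclic carbon of 18 (future C8) is pushed by both O1 and the silyloxy group, and its attack on the acid chloride of 13 regenerates the pyrone sextet with loss of TMSCl, giving 19, in the way 1,3-bis(silyloxy)dienes are γ-acylated by malonyl half chlorides. Et3N then enolises the 3-acyldihydrocoumarin, which expels its own aryloxide (E1cB) to acylketene 20, and the C7 enol of 20 is a dienylketene whose third π bond is the pyrone C4a=C8a bond. Ring A closes by C4a–C5 bond formation, either as a 6π electrocyclisation of that dienylketene or as the equivalent 6-(enolexo)-exo-trig Dieckmann attack of the pyrone dienolate on the lactone carbonyl, and tautomerisation to the 5,7-diol makes it irreversible. The closest known reaction types are the Chan–Brownbridge [3+3] arene synthesis, the Claisen cyclisation of pyrone-masked polyketides and the final stage of the Danheiser benzannulation. No stereocentre is created, since C3 of 13 and C8 of 19 become sp2. The selectivity needed is constitutional and is secured by connectivity: the two-ring chain sits on the only lateral carbon, next to the O1-bearing C8a, the three-ring chain sits on the central malonyl carbon that ends up between the two new C–OH carbons, the two malonyl carbonyls are interchangeable so that first attack through C4a instead of C8 converges on the same product, and the competing O-acylation, relactonisation and four- or eight-membered closures are reversible or strained.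

Step 15
Reactants: 21 8-{2-(benzyloxy)-5-[2-(benzyloxy)benzyl]benzyl}-6-(5-{2-(benzyloxy)-5-[2-(benzyloxy)benzyl]benzyl}-2-hydroxybenzyl)-5,7-dihydroxy-4H-chromen-4-one
Product: 22 5,7-bis(benzyloxy)-8-{2-(benzyloxy)-5-[2-(benzyloxy)benzyl]benzyl}-6-(2-(benzyloxy)-5-{2-(benzyloxy)-5-[2-(benzyloxy)benzyl]benzyl}benzyl)-4H-chromen-4-one
Conditions: BnBr (excess), K2CO3, Bu4NI (cat.), DMF, 70 °C
Reagents that add atoms: benzyl bromide BrCc1ccccc1
Why: Williamson etherification of the three phenols; heat and excess halide should overcome the chelation and crowding of the 5- and 7-hydroxyls, and the achiral chromone tolerates carbonate.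

Step 16
Reactants: 22 5,7-bis(benzyloxy)-8-{2-(benzyloxy)-5-[2-(benzyloxy)benzyl]benzyl}-6-(2-(benzyloxy)-5-{2-(benzyloxy)-5-[2-(benzyloxy)benzyl]benzyl}benzyl)-4H-chromen-4-one; 23 phenylboronic acid
Product: 24 (2S)-5,7-bis(benzyloxy)-8-{2-(benzyloxy)-5-[2-(benzyloxy)benzyl]benzyl}-6-(2-(benzyloxy)-5-{2-(benzyloxy)-5-[2-(benzyloxy)benzyl]benzyl}benzyl)-2-phenylchroman-4-one
Conditions: [Rh(OH)(cod)]2 (2.5 mol %), (S)-MeO-F12-BIPHEP (5.5 mol %), toluene–H2O, 25–40 °C
Reagents that add atoms: none
Why: Hayashi–Miyaura rhodium-catalysed asymmetric 1,4-addition to a chromone: the phenylrhodium species inserts into C2=C3 and the C2-symmetric electron-poor bisphosphine should direct phenyl to the Re face of C2 (O1 > C3 > H), which gives 2S by analogy with (S)-biaryl ligands and cyclohexenone (the antipodal ligand is used if a model run shows the opposite sense), while near-neutral, near-ambient conditions avoid retro-oxa-Michael racemisation.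

Step 17
Reactants: 24 (2S)-heptabenzyl ether of the target
Product: 25 sarmentosumin D, (2S)-5,7-dihydroxy-8-[2-hydroxy-5-(2-hydroxybenzyl)benzyl]-6-{2-hydroxy-5-[2-hydroxy-5-(2-hydroxybenzyl)benzyl]benzyl}-2-phenylchroman-4-one
Conditions: H2 (1 atm), 10 % Pd/C, EtOAc–MeOH, rt
Reagents that add atoms: none
Why: Hydrogenolysis of seven aryl benzyl ethers under neutral conditions should leave the diarylmethane CH2 groups, the C4 ketone and the C2–O1 bond intact when stopped at the calculated uptake, and it cannot epimerise C2 because neither acid nor base is present.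

Compound list
1 | 2-(benzyloxy)benzaldehyde | O=Cc1ccccc1OCc1ccccc1 | starting material
2 | 4-(tetrahydro-2H-pyran-2-yloxy)phenylmagnesium bromide | Br[Mg]c1ccc(OC2CCCCO2)cc1 | starting material
3 | [2-(benzyloxy)phenyl][4-(tetrahydro-2H-pyran-2-yloxy)phenyl]methanol | OC(c1ccccc1OCc1ccccc1)c1ccc(OC2CCCCO2)cc1 | intermediate
4 | 4-[2-(benzyloxy)benzyl]phenol | Oc1ccc(Cc2ccccc2OCc2ccccc2)cc1 | intermediate
5 | 5-[2-(benzyloxy)benzyl]-2-hydroxybenzaldehyde | O=Cc1cc(Cc2ccccc2OCc2ccccc2)ccc1O | intermediate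
6 | 2-(benzyloxy)-5-[2-(benzyloxy)benzyl]benzaldehyde | O=Cc1cc(Cc2ccccc2OCc2ccccc2)ccc1OCc1ccccc1 | intermediate
7 | {2-(benzyloxy)-5-[2-(benzyloxy)benzyl]phenyl}[4-(tetrahydro-2H-pyran-2-yloxy)phenyl]methanol | OC(c1cc(Cc2ccccc2OCc2ccccc2)ccc1OCc1ccccc1)c1ccc(OC2CCCCO2)cc1 | intermediate
8 | 4-{2-(benzyloxy)-5-[2-(benzyloxy)benzyl]benzyl}phenol | Oc1ccc(Cc2cc(Cc3ccccc3OCc3ccccc3)ccc2OCc2ccccc2)cc1 | intermediate
9 | 5-{2-(benzyloxy)-5-[2-(benzyloxy)benzyl]benzyl}-2-hydroxybenzaldehyde | O=Cc1cc(Cc2cc(Cc3ccccc3OCc3ccccc3)ccc2OCc2ccccc2)ccc1O | intermediate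
10 | Meldrum's acid (2,2-dimethyl-1,3-dioxane-4,6-dione) | CC1(C)OC(=O)CC(=O)O1 | starting material
11 | 6-{2-(benzyloxy)-5-[2-(benzyloxy)benzyl]benzyl}-2-oxo-2H-chromene-3-carboxylic acid | OC(=O)C1=Cc2cc(Cc3cc(Cc4ccccc4OCc4ccccc4)ccc3OCc3ccccc3)ccc2OC1=O | intermediate
12 | 6-{2-(benzyloxy)-5-[2-(benzyloxy)benzyl]benzyl}-2-oxochromane-3-carboxylic acid (racemic) | OC(=O)C1Cc2cc(Cc3cc(Cc4ccccc4OCc4ccccc4)ccc3OCc3ccccc3)ccc2OC1=O | intermediate
13 | 6-{2-(benzyloxy)-5-[2-(benzyloxy)benzyl]benzyl}-2-oxochromane-3-carbonyl chloride (racemic) | ClC(=O)C1Cc2cc(Cc3cc(Cc4ccccc4OCc4ccccc4)ccc3OCc3ccccc3)ccc2OC1=O | intermediate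
14 | 2-methyl-4H-pyran-4-one | CC1=CC(=O)C=CO1 | starting material
15 | 2-(2-{2-(benzyloxy)-5-[2-(benzyloxy)benzyl]phenyl}-2-hydroxyethyl)-4H-pyran-4-one (not isolated) | OC(CC1=CC(=O)C=CO1)c1cc(Cc2ccccc2OCc2ccccc2)ccc1OCc1ccccc1 | intermediate
16 | (E)-2-(2-{2-(benzyloxy)-5-[2-(benzyloxy)benzyl]phenyl}ethenyl)-4H-pyran-4-one | O=C1C=COC(/C=C/c2cc(Cc3ccccc3OCc3ccccc3)ccc2OCc2ccccc2)=C1 | intermediate
17 | 2-(2-{2-(benzyloxy)-5-[2-(benzyloxy)benzyl]phenyl}ethyl)-4H-pyran-4-one | O=C1C=COC(CCc2cc(Cc3ccccc3OCc3ccccc3)ccc2OCc2ccccc2)=C1 | intermediate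
18 | 2-(2-{2-(benzyloxy)-5-[2-(benzyloxy)benzyl]phenyl}ethylidene)-4-(trimethylsilyloxy)-2H-pyran | C[Si](C)(C)OC1=CC(=CCc2cc(Cc3ccccc3OCc3ccccc3)ccc2OCc2ccccc2)OC=C1 | intermediate
19 | C8-acylated pyrone: 4-pyrone bearing at C2 a CH(CH2Ar) group acylated by the 2-oxochroman-3-ylcarbonyl unit of 13 (not isolated) | O=C1C=COC(=C1)C(Cc1cc(Cc2ccccc2OCc2ccccc2)ccc1OCc1ccccc1)C(=O)C1Cc2cc(Cc3cc(Cc4ccccc4OCc4ccccc4)ccc3OCc3ccccc3)ccc2OC1=O | intermediate
20 | acylketene from lactone opening of 19 (not isolated) | O=C=C(Cc1cc(Cc2cc(Cc3ccccc3OCc3ccccc3)ccc2OCc2ccccc2)ccc1O)C(=O)C(Cc1cc(Cc2ccccc2OCc2ccccc2)ccc1OCc1ccccc1)C1=CC(=O)C=CO1 | intermediate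
21 | 8-{2-(benzyloxy)-5-[2-(benzyloxy)benzyl]benzyl}-6-(5-{2-(benzyloxy)-5-[2-(benzyloxy)benzyl]benzyl}-2-hydroxybenzyl)-5,7-dihydroxy-4H-chromen-4-one | O=C1C=COc2c(Cc3cc(Cc4ccccc4OCc4ccccc4)ccc3OCc3ccccc3)c(O)c(Cc3cc(Cc4cc(Cc5ccccc5OCc5ccccc5)ccc4OCc4ccccc4)ccc3O)c(O)c12 | intermediate
22 | heptabenzyl chromone (5,7-bis(benzyloxy) and all five chain phenols benzylated) | O=C1C=COc2c(Cc3cc(Cc4ccccc4OCc4ccccc4)ccc3OCc3ccccc3)c(OCc3ccccc3)c(Cc3cc(Cc4cc(Cc5ccccc5OCc5ccccc5)ccc4OCc4ccccc4)ccc3OCc3ccccc3)c(OCc3ccccc3)c12 | intermediate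
23 | phenylboronic acid | OB(O)c1ccccc1 | starting material
24 | (2S)-heptabenzyl flavanone | O=C1C[C@@H](c2ccccc2)Oc2c(Cc3cc(Cc4ccccc4OCc4ccccc4)ccc3OCc3ccccc3)c(OCc3ccccc3)c(Cc3cc(Cc4cc(Cc5ccccc5OCc5ccccc5)ccc4OCc4ccccc4)ccc3OCc3ccccc3)c(OCc3ccccc3)c21 | intermediate
25 | sarmentosumin D (2S) | O=C1C[C@@H](c2ccccc2)Oc2c(Cc3cc(Cc4ccccc4O)ccc3O)c(O)c(Cc3cc(Cc4cc(Cc5ccccc5O)ccc4O)ccc3O)c(O)c21 | target

Total step count: 17.
Longest linear sequence: 14 steps (1 → 2 → 3 → 4 → 5 → 6 → 7 → 8 → 9 → 10 → 14 → 15 → 16 → 17). The pyrone branch (steps 11–13) leaves the main line at 6.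

Steps most likely to fail

First, step 14 (proposed new method). The dienol ether may be protodesilylated by hydrogen chloride shed by the acid chloride. The derived ketene may self-condense faster than it forms the C7–C8 bond. The sequence may also stall after the first acylation. The fallback uses known ortho-quinone methide Friedel–Crafts chemistry on a preformed ring A and sets out from 5 and 9.
- NaBH4 reduction gives the saligenins 4-[2-(benzyloxy)benzyl]-2-(hydroxymethyl)phenol F1 and 4-{2-(benzyloxy)-5-[2-(benzyloxy)benzyl]benzyl}-2-(hydroxymethyl)phenol F2.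
- Heating F1 with commercial 5,7-dihydroxy-4H-chromen-4-one (ZnCl2, dioxane, reflux) should alkylate mainly C8, the site preferred in Mannich reactions of such chromones. This gives 8-{5-[2-(benzyloxy)benzyl]-2-hydroxybenzyl}-5,7-dihydroxy-4H-chromen-4-one F3, and the C6 isomer is removed by chromatography.
- The only remaining nucleophilic carbon, C6, is then alkylated in the same way with F2 to give the 6,8-dibenzylated tetraphenol F4.
- Exhaustive benzylation (BnBr, K2CO3, DMF) of its four phenols comes back to the route at 22.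

Second, step 16. Carbometalation may be slow because the C8 benzyl group and the 5-benzyloxy group crowd the enone. Protodeboronation may then consume the boronic acid, or ring opening may erode the enantiomeric purity. The fallback sets out from 22.
- Aqueous NaOH in dioxane cleaves the pyrone ring (retro-Claisen loss of formate) to the 2-hydroxyacetophenone F5, whose only free phenol is the former O1, so the 6/8 pattern is kept.
- Claisen–Schmidt condensation with benzaldehyde (KOH, EtOH) gives the (E)-2'-hydroxychalcone F6.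
- An organocatalytic asymmetric intramolecular oxa-Michael addition (bifunctional cinchona-alkaloid thiourea) closes ring C through that phenol and comes back to the route at 24, with enrichment by crystallisation if required.

Third, step 12 (together with step 11). The pyrone ring may open under ethoxide during the condensation. The conjugated styryl bond may also be reduced sluggishly, or partial saturation of the pyrone may compete. The fallback replaces condensation and hydrogenation by an sp3–sp3 alkylation and sets out from 6.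
- NaBH4 gives {2-(benzyloxy)-5-[2-(benzyloxy)benzyl]phenyl}methanol F7.
- PBr3 converts it into 1-(benzyloxy)-4-[2-(benzyloxy)benzyl]-2-(bromomethyl)benzene F8.
- Alkylation of the lateral lithium dienolate of 14 (LiHMDS, THF, −78 °C) with F8 comes back to the route at 17.

Further compounds
F1 | step 14 | 4-[2-(benzyloxy)benzyl]-2-(hydroxymethyl)phenol | OCc1cc(Cc2ccccc2OCc2ccccc2)ccc1O
F2 | step 14 | 4-{2-(benzyloxy)-5-[2-(benzyloxy)benzyl]benzyl}-2-(hydroxymethyl)phenol | OCc1cc(Cc2cc(Cc3ccccc3OCc3ccccc3)ccc2OCc2ccccc2)ccc1O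
F3 | step 14 | 8-{5-[2-(benzyloxy)benzyl]-2-hydroxybenzyl}-5,7-dihydroxy-4H-chromen-4-one | O=C1C=COc2c(Cc3cc(Cc4ccccc4OCc4ccccc4)ccc3O)c(O)cc(O)c12
F4 | step 14 | 8-{5-[2-(benzyloxy)benzyl]-2-hydroxybenzyl}-6-(5-{2-(benzyloxy)-5-[2-(benzyloxy)benzyl]benzyl}-2-hydroxybenzyl)-5,7-dihydroxy-4H-chromen-4-one | O=C1C=COc2c(Cc3cc(Cc4ccccc4OCc4ccccc4)ccc3O)c(O)c(Cc3cc(Cc4cc(Cc5ccccc5OCc5ccccc5)ccc4OCc4ccccc4)ccc3O)c(O)c12
F5 | step 16 | 1-[4,6-bis(benzyloxy)-2-hydroxy-3-(two-ring chain)-5-(three-ring chain)phenyl]ethanone, all chain phenols benzylated | CC(=O)c1c(O)c(Cc2cc(Cc3ccccc3OCc3ccccc3)ccc2OCc2ccccc2)c(OCc2ccccc2)c(Cc2cc(Cc3cc(Cc4ccccc4OCc4ccccc4)ccc3OCc3ccccc3)ccc2OCc2ccccc2)c1OCc1ccccc1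
F6 | step 16 | (E)-2'-hydroxychalcone derived from F5 and benzaldehyde | O=C(/C=C/c1ccccc1)c1c(O)c(Cc2cc(Cc3ccccc3OCc3ccccc3)ccc2OCc2ccccc2)c(OCc2ccccc2)c(Cc2cc(Cc3cc(Cc4ccccc4OCc4ccccc4)ccc3OCc3ccccc3)ccc2OCc2ccccc2)c1OCc1ccccc1
F7 | step 12 | {2-(benzyloxy)-5-[2-(benzyloxy)benzyl]phenyl}methanol | OCc1cc(Cc2ccccc2OCc2ccccc2)ccc1OCc1ccccc1
F8 | step 12 | 1-(benzyloxy)-4-[2-(benzyloxy)benzyl]-2-(bromomethyl)benzene | BrCc1cc(Cc2ccccc2OCc2ccccc2)ccc1OCc1ccccc1
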